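## Retrosynthetic overview

- Atom labels: C1 lactone C=O, C2 CH2, C3 CH–OO, C4 C(CH3)–O(lactone), C5 CH2, C6 C(CH3)(chain)–OO.
- Last bond made is C6–CH3. A methyl group is transferred to the bicyclic peroxycarbenium ion, and this sets C6.
- The 1,2-dioxane comes from O2 insertion into the C3–C6 bond of a lactone-fused cyclobutanol (four- to six-membered ring expansion). The cis ring fusion fixes C3.
- The cyclobutanol comes from the chain Grignard reagent plus a cyclobutanone. The cyclobutanone comes from an auxiliary-controlled keteniminium [2+2] on α-angelica lactone, which sets C4.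
- Ring order: γ-lactone (bought), then cyclobutane, then 1,2-dioxane. The chain comes from PhBr and two units of Br(CH2)6Cl.

Assumption: the (2R,5R)-auxiliary is taken to give the (1S,5S)-ketone 13. If the sense of induction is the opposite, the equally available (2S,5S)-amine is used.

## Route

Step 1
Reactants: 1 bromobenzene; 2 1-bromo-6-chlorohexane
Product: 4 (6-chlorohexyl)benzene, via phenylmagnesium bromide 3 (not isolated)
Conditions: Mg, THF, reflux; then 2, Li2CuCl4 (3 mol %), THF/NMP, 0 °C
Reagents that add atoms: none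
Why: Kochi-type copper-catalysed Grignard–alkyl halide cross-coupling reacts at C–Br much faster than at C–Cl, so the chloride survives as the handle for the next Grignard reagent (no stereocenter).

Step 2
Reactants: 4 (6-chlorohexyl)benzene; 2 1-bromo-6-chlorohexane
Product: 6 (12-chlorododecyl)benzene, via 6-phenylhexylmagnesium chloride 5 (not isolated)
Conditions: Mg, cat. I2, THF, reflux; then 2, Li2CuCl4 (3 mol %), THF/NMP, 0 °C
Reagents that add atoms: none
Why: The same Kochi sp3–sp3 coupling, again selective for bromide over chloride, completes the Ph(CH2)12 chain (no stereocenter).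

Step 3
Reactants: 7 acetyl chloride; 8 (2R,5R)-2,5-dimethylpyrrolidine
Product: 9 1-[(2R,5R)-2,5-dimethylpyrrolidin-1-yl]ethan-1-one
Conditions: aq NaOH, CH2Cl2, 0 °C
Reagents that add atoms: none
Why: Schotten–Baumann N-acylation attaches the two-carbon ketene equivalent (future C5 and C6) to the C2-symmetric auxiliary without touching its stereocenters.

Step 4
Reactants: 9 1-[(2R,5R)-2,5-dimethylpyrrolidin-1-yl]ethan-1-one; 10 α-angelica lactone (5-methylfuran-2(3H)-one)
Product: 13 (1S,5S)-1-methyl-2-oxabicyclo[3.2.0]heptane-3,6-dione, via keteniminium triflate 11 (not isolated), via cyclobutaniminium triflate 12 (not isolated)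
Conditions: Tf2O, 2,4,6-collidine, ClCH2CH2Cl, –20 to 60 °C; then H2O, 40 °C
Reagents that add atoms: water, O
Why: In this Ghosez keteniminium–alkene [2+2] cycloaddition (stepwise, cationic) the nucleophilic enol-ester carbon C3 attacks the central keteniminium carbon (C6) and the enamine carbon C5 closes on the C4 acyloxycarbenium ion, so the regiochemistry is fixed, the fusion is necessarily cis, and the C2-symmetric pyrrolidinium selects the alkene face that gives 4S (ee is upgraded by crystallising 13).

Step 5
Reactants: 6 (12-chlorododecyl)benzene; 13 (1S,5S)-1-methyl-2-oxabicyclo[3.2.0]heptane-3,6-dione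
Product: 15 (1S,5R,6R)-6-hydroxy-1-methyl-6-(12-phenyldodecyl)-2-oxabicyclo[3.2.0]heptan-3-one, via 12-phenyldodecylmagnesium chloride 14 (not isolated)
Conditions: Mg, cat. I2, THF, reflux; then 13, LaCl3·2LiCl (30 mol %), THF, –78 °C; AcOH quench at –78 °C
Reagents that add atoms: none
Why: Lanthanide-assisted Grignard 1,2-addition takes the strained cyclobutanone far faster than the lactone and without enolisation, attack on the convex face puts the chain exo and OH endo (this C6 center is erased in step 6), and the cold acid quench prevents translactonisation.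

Step 6
Reactants: 15 (1S,5R,6R)-6-hydroxy-1-methyl-6-(12-phenyldodecyl)-2-oxabicyclo[3.2.0]heptan-3-one
Product: 17 (1S,4S,6S)-4-hydroxy-6-methyl-4-(12-phenyldodecyl)-2,3,7-trioxabicyclo[4.3.0]nonan-8-one, via cis-hydroperoxy ketone 16 (not isolated)
Conditions: Co(acac)2 (10 mol %), O2 (1 atm), MeCN, 40 °C
Reagents that add atoms: dioxygen, O=O
Why: In this known Co(II)/O2 oxidative ring expansion of cyclobutanols the cobalt alkoxide gives an alkoxyl radical, strain-driven β-scission breaks C6–C3 (secondary radical) rather than C6–C5 (primary), the C3 radical captures O2, and hydroperoxide 16 closes on the new C6 ketone under neutral conditions that spare the β-acyloxy ketone; C3 ends up S because only the hydroperoxide cis to the C5 arm can form the cis-fused ring (the acyclic trans isomer is removed by chromatography), and the C6–OH sits axial for anomeric reasons.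

Step 7
Reactants: 17 (1S,4S,6S)-4-hydroxy-6-methyl-4-(12-phenyldodecyl)-2,3,7-trioxabicyclo[4.3.0]nonan-8-one
Product: 18 (1S,4S,6S)-6-methyl-8-oxo-4-(12-phenyldodecyl)-2,3,7-trioxabicyclo[4.3.0]nonan-4-yl acetate
Conditions: Ac2O, pyridine, DMAP (cat.), CH2Cl2, 0 °C
Reagents that add atoms: acetic anhydride, CC(=O)OC(C)=O
Why: DMAP-catalysed O-acylation locks the peroxyhemiketal in its closed form and installs a leaving group, so no free hydroperoxide or ketone meets the organoaluminium reagent in step 8 (C3 and C4 are untouched).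

Step 8
Reactants: 18 (1S,4S,6S)-6-methyl-8-oxo-4-(12-phenyldodecyl)-2,3,7-trioxabicyclo[4.3.0]nonan-4-yl acetate
Product: 20 plakortolide L, (1S,4S,6S)-4,6-dimethyl-4-(12-phenyldodecyl)-2,3,7-trioxabicyclo[4.3.0]nonan-8-one, via peroxycarbenium aluminate ion pair 19 (not isolated)
Conditions: AlMe3 (3 equiv), CH2Cl2, –78 to –30 °C; then aqueous work-up
Reagents that add atoms: trimethylaluminium, C[Al](C)C
Why: Proposed new method: AlMe3 abstracts the acetate of 18 to give the contact ion pair 19 (bicyclic peroxycarbenium ion with Me3Al(OAc)–), and the aluminate passes one methyl to C6 along the axial trajectory of the half-chair that keeps the C4 acyloxy group pseudoaxial and the C4 methyl pseudoequatorial, that is on the face cis to the lactone (the other face would build a syn-axial Me/Me contact), which gives 6S; the hindered O–O bond should survive because Al–CH3 is a poor nucleophile toward σ*(O–O) at –78 °C and the cation is quenched inside the ion pair; the closest known reactions are the Lewis-acid substitution of 1,2-dioxan-3-yl acetates with allylsilanes, silyl enol ethers or Et3SiH (3,6-cis selective) and the AlMe3 C-methylation of lactol and glycosyl acetates, but a simple alkyl-metal donor has not been used on a peroxycarbenium ion.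

## Compound list

1 | bromobenzene | Brc1ccccc1 | starting material
2 | 1-bromo-6-chlorohexane | ClCCCCCCBr | starting material
3 | phenylmagnesium bromide | Br[Mg]c1ccccc1 | intermediate
4 | (6-chlorohexyl)benzene | ClCCCCCCc1ccccc1 | intermediate
5 | 6-phenylhexylmagnesium chloride | Cl[Mg]CCCCCCc1ccccc1 | intermediate
6 | (12-chlorododecyl)benzene | ClCCCCCCCCCCCCc1ccccc1 | intermediate
7 | acetyl chloride | CC(=O)Cl | starting material
8 | (2R,5R)-2,5-dimethylpyrrolidine (auxiliary, recovered in step 4) | C[C@@H]1CC[C@@H](C)N1 | starting material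
9 | 1-[(2R,5R)-2,5-dimethylpyrrolidin-1-yl]ethan-1-one | C[C@@H]1CC[C@@H](C)N1C(C)=O | intermediate
10 | α-angelica lactone, 5-methylfuran-2(3H)-one | CC1=CCC(=O)O1 | starting material
11 | (2R,5R)-1-ethenylidene-2,5-dimethylpyrrolidinium triflate (keteniminium salt) | C[C@@H]1CC[C@@H](C)[N+]1=C=C.[O-]S(=O)(=O)C(F)(F)F | intermediate
12 | cyclobutaniminium triflate (C6 iminium form of 13 carrying the auxiliary) | C[C@@H]1CC[C@@H](C)[N+]1=C3C[C@]4(C)OC(=O)C[C@H]34.[O-]S(=O)(=O)C(F)(F)F | intermediate
13 | (1S,5S)-1-methyl-2-oxabicyclo[3.2.0]heptane-3,6-dione (cis-fused) | O=C1C[C@]2(C)OC(=O)C[C@H]12 | intermediate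
14 | 12-phenyldodecylmagnesium chloride | Cl[Mg]CCCCCCCCCCCCc1ccccc1 | intermediate
15 | (1S,5R,6R)-6-hydroxy-1-methyl-6-(12-phenyldodecyl)-2-oxabicyclo[3.2.0]heptan-3-one (chain exo, OH endo) | O[C@]1(CCCCCCCCCCCCc3ccccc3)C[C@]2(C)OC(=O)C[C@H]12 | intermediate
16 | (4S,5S)-4-hydroperoxy-5-methyl-5-(2-oxo-14-phenyltetradecyl)dihydrofuran-2(3H)-one (OOH cis to the keto side chain) | O=C(CCCCCCCCCCCCc1ccccc1)C[C@]2(C)OC(=O)C[C@@H]2OO | intermediate
17 | (1S,4S,6S)-4-hydroxy-6-methyl-4-(12-phenyldodecyl)-2,3,7-trioxabicyclo[4.3.0]nonan-8-one (OH cis to the lactone) | O[C@]1(CCCCCCCCCCCCc3ccccc3)C[C@]2(C)OC(=O)C[C@@H]2OO1 | intermediate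
18 | (1S,4S,6S)-6-methyl-8-oxo-4-(12-phenyldodecyl)-2,3,7-trioxabicyclo[4.3.0]nonan-4-yl acetate | CC(=O)O[C@]1(CCCCCCCCCCCCc3ccccc3)C[C@]2(C)OC(=O)C[C@@H]2OO1 | intermediate
19 | bicyclic peroxycarbenium ion (C6=O+) with acetoxytrimethylaluminate | C1(CCCCCCCCCCCCc3ccccc3)C[C@]2(C)OC(=O)C[C@@H]2O[O+]=1.CC(=O)O[Al-](C)(C)C | intermediate
20 | plakortolide L, (1S,4S,6S)-4,6-dimethyl-4-(12-phenyldodecyl)-2,3,7-trioxabicyclo[4.3.0]nonan-8-one | C[C@]1(CCCCCCCCCCCCc2ccccc2)C[C@]2(C)OC(=O)C[C@@H]2OO1 | target

## Step count and risks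

Total step count: 8. Longest linear sequence: 6 (steps 3, 4, 5, 6, 7, 8, or steps 1, 2, 5, 6, 7, 8).

**Step 4.** An unsubstituted keteniminium ion has not been tested on an enol lactone, and neither the level nor the sense of induction is known. The fallback sets out from 10 and comes back at 13.
- Dichloroketene (Cl3CCOCl, Zn–Cu, Et2O) adds to 10 to give racemic 7,7-dichloro-1-methyl-2-oxabicyclo[3.2.0]heptane-3,6-dione F1.
- Zn/AcOH removes both chlorines to give racemic 1-methyl-2-oxabicyclo[3.2.0]heptane-3,6-dione F2.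
- Ketalisation with (R,R)-hydrobenzoin (PPTS, benzene, water removal) gives the hydrobenzoin ketal of the (1S,5S)-ketone F3 and the hydrobenzoin ketal of the (1R,5R)-ketone F4.
- F3 and F4 are separated by chromatography or crystallisation, and aqueous TFA cleaves F3 to 13.

**Step 6.** O2 capture at C3 has little facial bias, so about half of the material may end up as the acyclic trans-hydroperoxide, and cobalt can degrade hydroperoxides. The fallback sets out from 15 and comes back at 17.
- PhI(OAc)2/I2 under visible light fragments the cyclobutanol by the alkoxyl-radical route. The bulky iodine donor delivers iodine anti to the keto side chain, giving (4R,5S)-4-iodo-5-methyl-5-(2-oxo-14-phenyltetradecyl)dihydrofuran-2(3H)-one F5.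
- Ethereal H2O2 then adds to the ketone.
- AgBF4 (Et2O, 0 °C) pulls the iodide, so the peroxyhemiketal OOH displaces it with inversion. This ionic closure gives the cis-fused 17 from the major iodide.

**Step 8.** This is the new methylation. The risks are attack of Al–CH3 on the O–O bond, proton loss from 19 to an enol peroxide, or the wrong face. The fallback uses known chemistry, sets out from 15 and comes back at 20.
- The iodide F5, made as above, loses HI with Et3N at 0 °C to give (S)-5-methyl-5-(2-oxo-14-phenyltetradecyl)furan-2(5H)-one F6.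
- Non-basic Zn/CH2Br2/TiCl4 methylenation gives (S)-5-methyl-5-(2-methylidene-14-phenyltetradecyl)furan-2(5H)-one F7.
- Cobalt-catalysed hydroperoxysilylation (Co(thd)2, O2, Et3SiH) of the 1,1-disubstituted alkene gives the triethylsilyl peroxide F8 as both C6 epimers.
- Mild acid desilylation followed by Et2NH in CF3CH2OH closes the ring by intramolecular oxa-Michael addition to the butenolide. This gives 20 and its C6 epimer F9, which are separated by chromatography.

Further compounds
F1 | step 4 | rac-7,7-dichloro-1-methyl-2-oxabicyclo[3.2.0]heptane-3,6-dione (cis-fused, both enantiomers) | O=C1C(Cl)(Cl)[C@]2(C)OC(=O)C[C@H]12.O=C1C(Cl)(Cl)[C@@]2(C)OC(=O)C[C@@H]12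
F2 | step 4 | rac-1-methyl-2-oxabicyclo[3.2.0]heptane-3,6-dione (cis-fused, both enantiomers) | O=C1C[C@]2(C)OC(=O)C[C@H]12.O=C1C[C@@]2(C)OC(=O)C[C@@H]12
F3 | step 4 | (R,R)-hydrobenzoin ketal (at C6) of (1S,5S)-1-methyl-2-oxabicyclo[3.2.0]heptane-3,6-dione | C13(O[C@H](c4ccccc4)[C@@H](c4ccccc4)O3)C[C@]2(C)OC(=O)C[C@H]12
F4 | step 4 | (R,R)-hydrobenzoin ketal (at C6) of (1R,5R)-1-methyl-2-oxabicyclo[3.2.0]heptane-3,6-dione | C13(O[C@H](c4ccccc4)[C@@H](c4ccccc4)O3)C[C@@]2(C)OC(=O)C[C@@H]12
F5 | step 6 | (4R,5S)-4-iodo-5-methyl-5-(2-oxo-14-phenyltetradecyl)dihydrofuran-2(3H)-one | O=C(CCCCCCCCCCCCc1ccccc1)C[C@]2(C)OC(=O)C[C@H]2I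
F6 | step 8 | (S)-5-methyl-5-(2-oxo-14-phenyltetradecyl)furan-2(5H)-one | O=C(CCCCCCCCCCCCc1ccccc1)C[C@]2(C)OC(=O)C=C2
F7 | step 8 | (S)-5-methyl-5-(2-methylidene-14-phenyltetradecyl)furan-2(5H)-one | C=C(CCCCCCCCCCCCc1ccccc1)C[C@]2(C)OC(=O)C=C2
F8 | step 8 | (5S)-5-methyl-5-[2-methyl-14-phenyl-2-(triethylsilylperoxy)tetradecyl]furan-2(5H)-one (both epimers at the peroxide carbon) | CC[Si](CC)(CC)OOC(C)(CCCCCCCCCCCCc1ccccc1)C[C@]2(C)OC(=O)C=C2
F9 | step 8 | (1S,4R,6S)-4,6-dimethyl-4-(12-phenyldodecyl)-2,3,7-trioxabicyclo[4.3.0]nonan-8-one (C6 epimer of 20) | C[C@@]1(CCCCCCCCCCCCc2ccccc2)C[C@]2(C)OC(=O)C[C@@H]2OO1
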